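**Strategy.** Ring B of the bicyclo[3.3.1]nonane (C9, C1, C8, C7, C6, C5) is treated as a formal [4+2] adduct and cut at C9–C1 and C7–C8 into a four-carbon silyl(vinyl)ketene C9=C5–C6=C7 and an isopropylidene acrylate C1=C8. In the key step the α-magnesiated acrylate adds to the ketene carbon C9 anti to silicon; the Z-trienolate closes C7–C8 by 6π-electrocyclisation, creating the gem-dimethyl carbon C8 beside the C7 stereocentre, and the β-keto ester enolate formed is prenylated at C1. Silicon and the ester are then excised, ring A (C2–C4) is bridged across C1/C5 by Effenberger annulation anti to the C7 geranyl group, and the enantiomer is selected in the C5 bridgehead prenylation.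

Key step: step 7

Remark: PPAP numbering is used (C1 bridgehead next to C8 = CMe2, C2–C4 diketone bridge, C5 second bridgehead, C6 CH2, C7 CH-geranyl, C9 bridging C=O); geranyl = (2E)-3,7-dimethylocta-2,6-dienyl, prenyl = 3-methylbut-2-enyl; enol tautomers are drawn as convenient; compounds 17–28 are racemates and the enantiomer that leads to 39 is drawn; absolute configuration is introduced by a kinetic resolution in step 12, which forgoes the slower-reacting enantiomer.

Step 1
Reactants: 1 geranyl bromide; 2 vinylmagnesium bromide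
Product: 3 (4E)-5,9-dimethyldeca-1,4,8-triene
Conditions: Li2CuCl4 (3 mol %), THF, −20 → 0 °C
Reagents that add atoms: vinylmagnesium bromide C=C[Mg]Br
Why: Copper-catalysed Grignard coupling should substitute the primary allylic bromide directly (SN2 mode) with retention of the E-trisubstituted alkene; no stereocentre is formed.

Step 2
Reactants: 3 (4E)-5,9-dimethyldeca-1,4,8-triene; 4 but-3-en-2-one
Product: 5 (3E,6E)-7,11-dimethyldodeca-3,6,10-trien-2-one
Conditions: second-generation Grubbs catalyst RuCl2(=CHPh)(PCy3)(H2IMes) (3 mol %), CH2Cl2, 40 °C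
Reagents that add atoms: but-3-en-2-one CC(=O)C=C
Why: Olefin cross-metathesis should engage only the monosubstituted alkene, leave the trisubstituted alkenes untouched and give the E-enone.

Step 3
Reactants: 5 (3E,6E)-7,11-dimethyldodeca-3,6,10-trien-2-one; 6 4-acetamidobenzenesulfonyl azide
Product: 8 (3E,6E)-1-diazo-7,11-dimethyldodeca-3,6,10-trien-2-one, via trifluoroacetyl diketone 7 (not isolated)
Conditions: LiN(SiMe3)2, THF, −78 °C; CF3CO2CH2CF3; aq. HCl; then 6, Et3N, H2O, MeCN, rt
Reagents that add atoms: 4-acetamidobenzenesulfonyl azide CC(=O)Nc1ccc(cc1)S(=O)(=O)N=[N+]=[N-]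
Why: Detrifluoroacetylative diazo transfer: the kinetic methyl enolate is trifluoroacetylated and the activated 1,3-diketone accepts the diazo group with loss of the trifluoroacetyl group, leaving the E-enone intact.

Step 4
Reactants: 8 (3E,6E)-1-diazo-7,11-dimethyldodeca-3,6,10-trien-2-one; 9 triisopropylsilyl trifluoromethanesulfonate
Product: 10 (3E,6E)-1-diazo-7,11-dimethyl-1-(triisopropylsilyl)dodeca-3,6,10-trien-2-one
Conditions: i-Pr2NEt, Et2O–hexane, 0 °C → rt
Reagents that add atoms: triisopropylsilyl trifluoromethanesulfonate CC(C)[Si](C(C)C)(C(C)C)OS(=O)(=O)C(F)(F)F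
Why: C-Silylation of the nucleophilic diazo carbon by the silyl triflate is the established entry to α-silyl α-diazo ketones.

Step 5
Reactants: 10 (3E,6E)-1-diazo-7,11-dimethyl-1-(triisopropylsilyl)dodeca-3,6,10-trien-2-one
Product: 11 (3E,6E)-7,11-dimethyl-2-(triisopropylsilyl)dodeca-1,3,6,10-tetraen-1-one
Conditions: hν (300 nm), benzene, rt
Reagents that add atoms: none
Why: Photochemical Wolff rearrangement (loss of N2, 1,2-shift of the alkenyl group) should give the silyl(vinyl)ketene, which the bulky silyl group makes isolable, with the E-alkene retained.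

Step 6
Reactants: 12 2-bromo-3-methylbut-2-enoic acid; 13 2-(trimethylsilyl)ethanol
Product: 14 2-(trimethylsilyl)ethyl 2-bromo-3-methylbut-2-enoate
Conditions: DCC, DMAP (cat.), CH2Cl2, 0 °C → rt
Reagents that add atoms: 2-(trimethylsilyl)ethanol C[Si](C)(C)CCO
Why: Steglich esterification installs a fluoride-cleavable ester that later activates C8 and C1 and is then removed without trace.

Step 7
Reactants: 14 2-(trimethylsilyl)ethyl 2-bromo-3-methylbut-2-enoate; 11 (3E,6E)-7,11-dimethyl-2-(triisopropylsilyl)dodeca-1,3,6,10-tetraen-1-one; 15 prenyl bromide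
Product: 19 2-(trimethylsilyl)ethyl 5-geranyl-6,6-dimethyl-2-oxo-1-prenyl-3-(triisopropylsilyl)cyclohex-3-ene-1-carboxylate (racemic), via alkenylmagnesium chloride 16 (not isolated), via magnesium trienolate 17 (not isolated), via cyclised magnesium enolate 18 (not isolated)
Conditions: 14, i-PrMgCl·LiCl, THF, −40 °C; 11, −40 → 25 °C; then 15, DMPU, 25 → 45 °C
Reagents that add atoms: prenyl bromide CC(C)=CCBr
Why: Proposed new method: Br/Mg exchange gives the α-magnesio acrylate 16, whose C1 adds to the ketene carbon C9 of 11 from the side opposite the bulky Si(i-Pr)3 group (C9–C1 bond), so that C1 and the C6=C7 vinyl group are cis on the C9=C5 enolate bond of trienolate 17. Magnesium chelation between the enolate oxygen and the ester carbonyl should hold C8 over C7, and ring B closes by thermal disrotatory 6π-electrocyclisation of the 3-oxidohexatriene C8=C1–C9=C5–C6=C7 (polarity-matched attack of the dienolate γ-carbon C7 on the acrylate β-carbon C8, formally 6-endo-trig), driven by formation of the chelated β-keto ester enolate 18 (C7–C8 bond, quaternary C8). The closest known reaction types are the [4+1] annulation of (trialkylsilyl)vinylketenes, in which a carbon nucleophile adds to the ketene carbon anti to silicon and the Z-dienolate then cyclises, and the alkoxide-accelerated 4π-opening/6π-closure cascades of alkenylcyclobutenoxides. C7 is created without absolute control (racemate, resolved in step 12) from the E-configured triene terminus; C1 becomes quaternary on C-prenylation of 18 but is erased in step 8. The step needs C-attack at C9 with Z-trienolate geometry and ring closure faster than proton transfer or a [1,7]-hydrogen shift; the silyl group, the magnesium chelate and the acceptor ester on C1 are there to secure this.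

Step 8
Reactants: 19 2-(trimethylsilyl)ethyl 5-geranyl-6,6-dimethyl-2-oxo-1-prenyl-3-(triisopropylsilyl)cyclohex-3-ene-1-carboxylate
Product: 21 4-geranyl-3,3-dimethyl-2-prenylcyclohexan-1-one (racemic at C4; both C2 epimers), via lithium enolate 20 (not isolated)
Conditions: LiBH(s-Bu)3, THF, −78 °C; then Bu4NF, THF, 0 → 50 °C; aq. NH4Cl
Reagents that add atoms: none
Why: The hindered, β-unsubstituted enone should be reduced in the 1,4-sense, and fluoride then cleaves the silylethyl ester (ethene loss, decarboxylation of the β-keto carboxylate) and the α-silyl ketone C–Si bond; C1 becomes an epimerisable CH of no consequence and C7 is untouched.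

Step 9
Reactants: 21 4-geranyl-3,3-dimethyl-2-prenylcyclohexan-1-one; 22 chlorotrimethylsilane
Product: 24 [(4-geranyl-5,5-dimethyl-6-prenylcyclohex-1-en-1-yl)oxy]trimethylsilane (racemic), via lithium enolate 23 (not isolated)
Conditions: LiN(i-Pr)2, THF, −78 °C; then 22, Et3N
Reagents that add atoms: chlorotrimethylsilane C[Si](C)(C)Cl
Why: Kinetic deprotonation should occur at the unhindered C5 methylene rather than at the tertiary, neopentyl C1–H, and O-silylation fixes this enolate as the silyl enol ether.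

Step 10
Reactants: 24 [(4-geranyl-5,5-dimethyl-6-prenylcyclohex-1-en-1-yl)oxy]trimethylsilane; 25 malonyl dichloride
Product: 26 rac-(1R,5S,7R)-7-geranyl-8,8-dimethyl-1-prenylbicyclo[3.3.1]nonane-2,4,9-trione
Conditions: Et2O, −20 °C → rt; then aq. KOH, BnEt3NCl; H3O+
Reagents that add atoms: malonyl dichloride O=C(Cl)CC(Cl)=O
Why: Effenberger cyclisation (α,α′-annulation): the enol ether is C-acylated at C5 and the second acyl chloride acylates C1 through the ketone enol, both on the ring face syn to the axial H7 and anti to the equatorial geranyl group, which sets C1 and C5 relative to C7 (7-exo), as known for the analogous 7-prenyl ketone.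

Step 11
Reactants: 26 rac-(1R,5S,7R)-7-geranyl-8,8-dimethyl-1-prenylbicyclo[3.3.1]nonane-2,4,9-trione; 27 dimethyl sulfate
Product: 28 rac-(1R,5S,7R)-7-geranyl-2-methoxy-8,8-dimethyl-1-prenylbicyclo[3.3.1]non-2-ene-4,9-dione
Conditions: K2CO3, acetone, reflux; chromatographic separation from the 4-methoxy regioisomer
Reagents that add atoms: dimethyl sulfate COS(=O)(=O)OC
Why: O-Methylation of the vinylogous acid gives the vinylogous ester that makes H5 and H3 selectively removable; the isomer with the C4 carbonyl next to H5 is carried on and the other can be hydrolysed and recycled.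

Step 12
Reactants: 28 rac-(1R,5S,7R)-7-geranyl-2-methoxy-8,8-dimethyl-1-prenylbicyclo[3.3.1]non-2-ene-4,9-dione; 15 prenyl bromide
Product: 30 (1R,5S,7R)-7-geranyl-2-methoxy-8,8-dimethyl-1,5-diprenylbicyclo[3.3.1]non-2-ene-4,9-dione, via bridgehead organolithium 29 (not isolated)
Conditions: dilithium (1R,2R)-N,N′-bis[(R)-1-phenylethyl]-1,2-diphenylethane-1,2-diamide or its enantiomer (0.6 equiv, from the diamine and n-BuLi), LiCl, THF, −100 → −78 °C; then 15
Reagents that add atoms: prenyl bromide CC(C)=CCBr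
Why: Kinetic resolution by enantioselective bridgehead deprotonation, known for the 7-prenyl analogue: the antipode of the amide that removes H5 of (1R,5S,7R)-28 faster is used, the pyramidal bridgehead carbanion is alkylated with retention to make C5 quaternary, and the slow enantiomer is recovered unchanged.

Step 13
Reactants: 31 3,4-dihydroxybenzoic acid; 32 tert-butyl(chloro)dimethylsilane
Product: 33 tert-butyldimethylsilyl 3,4-bis(tert-butyldimethylsilyloxy)benzoate
Conditions: imidazole, DMF, rt
Reagents that add atoms: tert-butyl(chloro)dimethylsilane CC(C)(C)[Si](C)(C)Cl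
Why: Exhaustive silylation protects the catechol against the organolithium chemistry of step 15 and gives a silyl ester ready for conversion to the acid chloride.

Step 14
Reactants: 33 tert-butyldimethylsilyl 3,4-bis(tert-butyldimethylsilyloxy)benzoate; 34 oxalyl chloride
Product: 35 3,4-bis(tert-butyldimethylsilyloxy)benzoyl chloride
Conditions: DMF (cat.), CH2Cl2, 0 °C → rt
Reagents that add atoms: oxalyl chloride O=C(Cl)C(Cl)=O
Why: Silyl esters are converted into acid chlorides by the chloroiminium reagent under neutral conditions that leave aryl silyl ethers intact.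

Step 15
Reactants: 30 (1R,5S,7R)-7-geranyl-2-methoxy-8,8-dimethyl-1,5-diprenylbicyclo[3.3.1]non-2-ene-4,9-dione; 35 3,4-bis(tert-butyldimethylsilyloxy)benzoyl chloride
Product: 37 (1R,5R,7R)-3-[3,4-bis(tert-butyldimethylsilyloxy)benzoyl]-7-geranyl-2-methoxy-8,8-dimethyl-1,5-diprenylbicyclo[3.3.1]non-2-ene-4,9-dione, via vinyllithium 36 (not isolated)
Conditions: lithium 2,2,6,6-tetramethylpiperidide, THF, −78 °C; then 35, −78 → 0 °C
Reagents that add atoms: 3,4-bis(tert-butyldimethylsilyloxy)benzoyl chloride O=C(Cl)c1ccc(O[Si](C)(C)C(C)(C)C)c(O[Si](C)(C)C(C)(C)C)c1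
Why: With both bridgeheads quaternary, the hindered amide should lithiate only the vinylic C3–H of the vinylogous ester, and the vinyllithium is C-acylated by the acid chloride; no stereocentre is touched.

Step 16
Reactants: 37 (1R,5R,7R)-3-[3,4-bis(tert-butyldimethylsilyloxy)benzoyl]-7-geranyl-2-methoxy-8,8-dimethyl-1,5-diprenylbicyclo[3.3.1]non-2-ene-4,9-dione; 38 lithium hydroxide
Product: 39 oblongifolin B
Conditions: LiOH, H2O–dioxane, 90 °C, argon; then aq. HCl
Reagents that add atoms: lithium hydroxide [Li+].[OH-]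
Why: Hydroxide should hydrolyse the vinylogous methyl ester by addition–elimination at C2 and cleave both aryl silyl ethers, releasing the enolised β-triketone and the catechol; no stereocentre is epimerisable.

**Compound list**

1 | geranyl bromide, (2E)-1-bromo-3,7-dimethylocta-2,6-diene | CC(C)=CCC/C(C)=C/CBr | starting material
2 | vinylmagnesium bromide | C=C[Mg]Br | starting material
3 | (4E)-5,9-dimethyldeca-1,4,8-triene | CC(C)=CCC/C(C)=C/CC=C | intermediate
4 | but-3-en-2-one | CC(=O)C=C | starting material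
5 | (3E,6E)-7,11-dimethyldodeca-3,6,10-trien-2-one | CC(C)=CCC/C(C)=C/C/C=C/C(C)=O | intermediate
6 | 4-acetamidobenzenesulfonyl azide | CC(=O)Nc1ccc(cc1)S(=O)(=O)N=[N+]=[N-] | starting material
7 | (5E,8E)-1,1,1-trifluoro-9,13-dimethyltetradeca-5,8,12-triene-2,4-dione (not isolated) | CC(C)=CCC/C(C)=C/C/C=C/C(=O)CC(=O)C(F)(F)F | intermediate
8 | (3E,6E)-1-diazo-7,11-dimethyldodeca-3,6,10-trien-2-one | CC(C)=CCC/C(C)=C/C/C=C/C(=O)C=[N+]=[N-] | intermediate
9 | triisopropylsilyl trifluoromethanesulfonate | CC(C)[Si](C(C)C)(C(C)C)OS(=O)(=O)C(F)(F)F | starting material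
10 | (3E,6E)-1-diazo-7,11-dimethyl-1-(triisopropylsilyl)dodeca-3,6,10-trien-2-one | CC(C)=CCC/C(C)=C/C/C=C/C(=O)C(=[N+]=[N-])[Si](C(C)C)(C(C)C)C(C)C | intermediate
11 | (3E,6E)-7,11-dimethyl-2-(triisopropylsilyl)dodeca-1,3,6,10-tetraen-1-one, the silyl(vinyl)ketene | CC(C)=CCC/C(C)=C/C/C=C/C(=C=O)[Si](C(C)C)(C(C)C)C(C)C | intermediate
12 | 2-bromo-3-methylbut-2-enoic acid | CC(C)=C(Br)C(=O)O | starting material
13 | 2-(trimethylsilyl)ethanol | C[Si](C)(C)CCO | starting material
14 | 2-(trimethylsilyl)ethyl 2-bromo-3-methylbut-2-enoate | CC(C)=C(Br)C(=O)OCC[Si](C)(C)C | intermediate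
15 | prenyl bromide, 1-bromo-3-methylbut-2-ene | CC(C)=CCBr | starting material
16 | 2-(trimethylsilyl)ethyl 2-(chloromagnesio)-3-methylbut-2-enoate (not isolated) | CC(C)=C([Mg]Cl)C(=O)OCC[Si](C)(C)C | intermediate
17 | chloromagnesium trienolate from 16 and 11, C1 and C6 cis on the C9=C5 enolate bond (not isolated) | CC(C)=CCC/C(C)=C/C/C=C/C(=C(\C(C(=O)OCC[Si](C)(C)C)=C(C)C)O[Mg]Cl)[Si](C(C)C)(C(C)C)C(C)C | intermediate
18 | chloromagnesium enolate of 2-(trimethylsilyl)ethyl 5-geranyl-6,6-dimethyl-2-oxo-3-(triisopropylsilyl)cyclohex-3-ene-1-carboxylate (racemic, not isolated) | CC(C)=CCC/C(C)=C/C[C@@H]1C=C([Si](C(C)C)(C(C)C)C(C)C)C(O[Mg]Cl)=C(C(=O)OCC[Si](C)(C)C)C1(C)C | intermediate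
19 | 2-(trimethylsilyl)ethyl 5-geranyl-6,6-dimethyl-2-oxo-1-prenyl-3-(triisopropylsilyl)cyclohex-3-ene-1-carboxylate (racemic; C1 configuration not defined) | CC(C)=CCC/C(C)=C/C[C@@H]1C=C([Si](C(C)C)(C(C)C)C(C)C)C(=O)C(CC=C(C)C)(C(=O)OCC[Si](C)(C)C)C1(C)C | intermediate
20 | lithium enolate formed by 1,4-reduction of 19 (not isolated) | CC(C)=CCC/C(C)=C/C[C@@H]1CC([Si](C(C)C)(C(C)C)C(C)C)=C(O[Li])C(CC=C(C)C)(C(=O)OCC[Si](C)(C)C)C1(C)C | intermediate
21 | 4-geranyl-3,3-dimethyl-2-prenylcyclohexan-1-one (racemic at C4; both C2 epimers) | CC(C)=CCC/C(C)=C/C[C@@H]1CCC(=O)C(CC=C(C)C)C1(C)C | intermediate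
22 | chlorotrimethylsilane | C[Si](C)(C)Cl | starting material
23 | lithium 4-geranyl-5,5-dimethyl-6-prenylcyclohex-1-en-1-olate (not isolated) | CC(C)=CCC/C(C)=C/C[C@@H]1CC=C(O[Li])C(CC=C(C)C)C1(C)C | intermediate
24 | [(4-geranyl-5,5-dimethyl-6-prenylcyclohex-1-en-1-yl)oxy]trimethylsilane (racemic) | CC(C)=CCC/C(C)=C/C[C@@H]1CC=C(O[Si](C)(C)C)C(CC=C(C)C)C1(C)C | intermediate
25 | malonyl dichloride | O=C(Cl)CC(Cl)=O | starting material
26 | rac-(1R,5S,7R)-7-geranyl-8,8-dimethyl-1-prenylbicyclo[3.3.1]nonane-2,4,9-trione (7-exo) | CC(C)=CCC/C(C)=C/C[C@@H]1C[C@@H]2C(=O)[C@@](CC=C(C)C)(C(=O)CC2=O)C1(C)C | intermediate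
27 | dimethyl sulfate | COS(=O)(=O)OC | starting material
28 | rac-(1R,5S,7R)-7-geranyl-2-methoxy-8,8-dimethyl-1-prenylbicyclo[3.3.1]non-2-ene-4,9-dione | CC(C)=CCC/C(C)=C/C[C@@H]1C[C@@H]2C(=O)[C@@](CC=C(C)C)(C(OC)=CC2=O)C1(C)C | intermediate
29 | 5-lithio derivative of (1R,5S,7R)-28 (not isolated) | CC(C)=CCC/C(C)=C/C[C@@H]1C[C@]2([Li])C(=O)[C@@](CC=C(C)C)(C(OC)=CC2=O)C1(C)C | intermediate
30 | (1R,5S,7R)-7-geranyl-2-methoxy-8,8-dimethyl-1,5-diprenylbicyclo[3.3.1]non-2-ene-4,9-dione | CC(C)=CCC/C(C)=C/C[C@@H]1C[C@]2(CC=C(C)C)C(=O)[C@@](CC=C(C)C)(C(OC)=CC2=O)C1(C)C | intermediate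
31 | 3,4-dihydroxybenzoic acid | O=C(O)c1ccc(O)c(O)c1 | starting material
32 | tert-butyl(chloro)dimethylsilane | CC(C)(C)[Si](C)(C)Cl | starting material
33 | tert-butyldimethylsilyl 3,4-bis(tert-butyldimethylsilyloxy)benzoate | CC(C)(C)[Si](C)(C)OC(=O)c1ccc(O[Si](C)(C)C(C)(C)C)c(O[Si](C)(C)C(C)(C)C)c1 | intermediate
34 | oxalyl chloride | O=C(Cl)C(Cl)=O | starting material
35 | 3,4-bis(tert-butyldimethylsilyloxy)benzoyl chloride | O=C(Cl)c1ccc(O[Si](C)(C)C(C)(C)C)c(O[Si](C)(C)C(C)(C)C)c1 | intermediate
36 | 3-lithio derivative of 30 (not isolated) | CC(C)=CCC/C(C)=C/C[C@@H]1C[C@]2(CC=C(C)C)C(=O)[C@@](CC=C(C)C)(C(OC)=C([Li])C2=O)C1(C)C | intermediate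
37 | (1R,5R,7R)-3-[3,4-bis(tert-butyldimethylsilyloxy)benzoyl]-7-geranyl-2-methoxy-8,8-dimethyl-1,5-diprenylbicyclo[3.3.1]non-2-ene-4,9-dione | CC(C)=CCC/C(C)=C/C[C@@H]1C[C@]2(CC=C(C)C)C(=O)[C@@](CC=C(C)C)(C(OC)=C(C(=O)c3ccc(O[Si](C)(C)C(C)(C)C)c(O[Si](C)(C)C(C)(C)C)c3)C2=O)C1(C)C | intermediate
38 | lithium hydroxide | [Li+].[OH-] | starting material
39 | oblongifolin B, (1S,5S,7R)-3-(3,4-dihydroxybenzoyl)-7-geranyl-4-hydroxy-8,8-dimethyl-1,5-diprenylbicyclo[3.3.1]non-3-ene-2,9-dione | CC(C)=CCC/C(C)=C/C[C@@H]1C[C@]2(CC=C(C)C)C(=O)[C@@](CC=C(C)C)(C(=O)C(C(=O)c3ccc(O)c(O)c3)=C2O)C1(C)C | target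

**Step count.** Total: 16 steps. Longest linear sequence: 13 steps (steps 1–5, 7–12, 15 and 16).

**Steps most likely to fail**

Step 7 (the annulation). The Grignard reagent may add on the silicon side of the ketene and give the E-trienolate, which cannot close. Proton transfer or a [1,7]-hydrogen shift from a C8 methyl group may outrun the electrocyclisation. The chelated magnesium enolate may be prenylated on oxygen or not at all. The fallback uses known chemistry only, sets out from 1 and comes back at 21. The kinetic lithium enolate of commercial 3-ethoxycyclohex-2-en-1-one (LiN(i-Pr)2, THF, −78 °C) is alkylated with 1 to give 3-ethoxy-6-geranylcyclohex-2-en-1-one F1 (Stork–Danheiser alkylation). Addition of MeLi and acidic hydrolysis with transposition give 4-geranyl-3-methylcyclohex-2-en-1-one F2. Conjugate addition of Me2CuLi then creates the gem-dimethyl carbon, and the enolate is trapped with 15 to give 21.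

Step 10 (Effenberger cyclisation). The mono-acylated acid chloride may close on oxygen to an enol lactone or oligomerise instead of acylating the hindered C1, and HCl may cleave the silyl enol ether before the first acylation. The fallback sets out from 21 and comes back at 26. Condensation with pyrrolidine gives the less substituted pyrrolidine enamine F3. α,α′-Annulation with acryloyl chloride (N-acylation, [3,3]-shift, ring closure at C1) gives 7-geranyl-8,8-dimethyl-1-prenylbicyclo[3.3.1]nonane-2,9-dione F4. Dehydrogenation with IBX gives the enone F5 and nucleophilic epoxidation (t-BuOOH, DBU) gives the epoxy ketone F6. Isomerisation of the epoxy ketone to the β-diketone with Pd(PPh3)4 and dppe gives 26.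

Step 12 (kinetic resolution). The rate difference between the two enantiomers in the bridgehead deprotonation may be too small for useful enantiomeric purity, or the bridgehead anion may be protonated before it is alkylated. The fallback sets out from 28 and comes back at 30. Achiral bridgehead lithiation with LiN(i-Pr)2 and alkylation with 15 gives 30 together with its mirror image ent-30 F7 as the racemate. The enantiomers are then separated by preparative chromatography on a chiral stationary phase.

**Further compounds**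

F1 | step 7 | 3-ethoxy-6-geranylcyclohex-2-en-1-one (racemic) | CCOC1=CC(=O)C(C/C=C(\C)CCC=C(C)C)CC1
F2 | step 7 | 4-geranyl-3-methylcyclohex-2-en-1-one (racemic) | CC1=CC(=O)CCC1C/C=C(\C)CCC=C(C)C
F3 | step 10 | 1-(4-geranyl-5,5-dimethyl-6-prenylcyclohex-1-en-1-yl)pyrrolidine (racemic) | CC(C)=CCC/C(C)=C/C[C@@H]1CC=C(N2CCCC2)C(CC=C(C)C)C1(C)C
F4 | step 10 | rac-7-geranyl-8,8-dimethyl-1-prenylbicyclo[3.3.1]nonane-2,9-dione (7-exo) | CC(C)=CCC/C(C)=C/C[C@@H]1C[C@@H]2C(=O)[C@@](CC=C(C)C)(C(=O)CC2)C1(C)C
F5 | step 10 | rac-7-geranyl-8,8-dimethyl-1-prenylbicyclo[3.3.1]non-3-ene-2,9-dione | CC(C)=CCC/C(C)=C/C[C@@H]1C[C@@H]2C(=O)[C@@](CC=C(C)C)(C(=O)C=C2)C1(C)C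
F6 | step 10 | rac-3,4-epoxy-7-geranyl-8,8-dimethyl-1-prenylbicyclo[3.3.1]nonane-2,9-dione | CC(C)=CCC/C(C)=C/C[C@@H]1C[C@@H]2C(=O)[C@@](CC=C(C)C)(C(=O)C3OC32)C1(C)C
F7 | step 12 | ent-30, (1S,5R,7S)-7-geranyl-2-methoxy-8,8-dimethyl-1,5-diprenylbicyclo[3.3.1]non-2-ene-4,9-dione | CC(C)=CCC/C(C)=C/C[C@H]1C[C@@]2(CC=C(C)C)C(=O)[C@](CC=C(C)C)(C(OC)=CC2=O)C1(C)C
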